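## Retrosynthetic overview

- Numbering (tricyclo[5.2.2.0(1,6)]undecane core): ring A = C1–C6 (C1 quaternary bridgehead, C2 = CMe2, C6 = methyl-bearing one-carbon bridge); C7 = bridgehead CH, C8 = C–O, C9 and C10 = CH2, C11 = C=CH2.
- Last: caffeate on O8 (hydrogen malonate, then Knoevenagel–Doebner with 3,4-dihydroxybenzaldehyde); 8-exo-OH from endo hydride delivery to the C8 ketone; C11 methylidene by Wittig.
- Bicyclo[2.2.1] closure by silylative aldol bond C7–C8 (aldehyde from a C1 allyl group); before it, cyclopentanone C1–C10–C11–C7–C6 by cationic chloro-olefin annulation (bond C6–C7, cis to ring A); C1 stereocentre by enantioconvergent Pd-catalysed decarboxylative allylation.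
- Key disconnection: ring A is made first, from acyclic material, by a formal [3+3] annulation forming C4–C5 and C1–C2 in one operation (1,3-bis(silyl enol ether) C5–C6–C1 plus prenal dimethyl acetal C4–C3–C2).
- Enabling feature: in ring A, C6 lies between C5H2 and C1, and C1 carries C2Me2; with C6 at the ketone level, C5 and C1 are the gamma and alpha carbons of a β-keto ester (1,3-bis-nucleophile) and C4–C3–C2 is a prenyl-type 1,3-bis-electrophile with its tertiary end at C2. Ring order: A, cyclopentanone, C8–C9 bridge.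

Key step: step 4

Assumption: the sense of induction of (S)-t-Bu-PHOX in step 6 is taken from the simple 2-alkyl-2-allylcyclohexanone series; if it proves reversed, the (R)-ligand is used.

## Route

Step 1
Reactants: 1 2,2,6-trimethyl-4H-1,3-dioxin-4-one; 2 2-(trimethylsilyl)ethanol
Product: 4 2-(trimethylsilyl)ethyl 3-oxobutanoate, via acetylketene 3 (not isolated)
Conditions: xylene, 140 °C, distil off acetone
Reagents that add atoms: none
Why: Thermolysis of the dioxinone gives acetylketene, which the alcohol traps (acetoacetylation).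

Step 2
Reactants: 4 2-(trimethylsilyl)ethyl 3-oxobutanoate; 5 2,3-dichloroprop-1-ene
Product: 7 2-(trimethylsilyl)ethyl 2-acetyl-4-chloropent-4-enoate (racemic), via sodium enolate 6 (not isolated)
Conditions: NaH, THF, 0 °C; then 5, NaI (cat.), 55 °C
Reagents that add atoms: none
Why: C-Alkylation of a β-keto ester enolate by an allylic chloride installs the masked acetonyl arm (future C10–C11–C7).

Step 3
Reactants: 7 2-(trimethylsilyl)ethyl 2-acetyl-4-chloropent-4-enoate
Product: 10 2-(trimethylsilyl)ethyl-derived 1,3-bis(trimethylsilyloxy)diene [2-(2-chloroprop-2-en-1-yl)-1-[2-(trimethylsilyl)ethoxy]-1,3-bis(trimethylsilyloxy)buta-1,3-diene], via silyl enol ether 8 (not isolated), via lithium dienolate 9 (not isolated)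
Conditions: Me3SiCl, Et3N, toluene, 25 °C, filter; then LDA, THF, −78 °C; Me3SiCl, −78 → 0 °C
Reagents that add atoms: chlorotrimethylsilane C[Si](C)(C)Cl
Why: Standard two-stage preparation of a 1,3-bis(silyl enol ether): O-silylation of the β-keto ester, then γ-deprotonation of the vinylogous ester methyl group and a second O-silylation.

Step 4
Reactants: 10 1,3-bis(trimethylsilyloxy)diene; 11 1,1-dimethoxy-3-methylbut-2-ene
Product: 13 2-(trimethylsilyl)ethyl 1-(2-chloroprop-2-en-1-yl)-2,2-dimethyl-6-oxocyclohex-3-ene-1-carboxylate (racemic), via open-chain silyl ketene acetal 12 (not isolated)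
Conditions: TMSOTf (0.2 equiv), CH2Cl2, −78 → −20 °C; aq. NaHCO3
Reagents that add atoms: none
Why: Proposed new method: TMSOTf ionises acetal 11 to its methoxy-substituted allyl cation, the terminal CH2 of 10 (its most nucleophilic carbon) adds at the acetal carbon in a vinylogous Mukaiyama addition to give 12 (bond C5–C4), and TMSOTf then ionises the allylic methyl ether of 12 to a prenyl-type cation whose tertiary terminus is attacked by the remaining tetrasubstituted silyl ketene acetal carbon (bond C1–C2), each Si–O cleavage returning the silyl triflate. The closest known reaction types are the Lewis-acid formal [3+3] cyclisation of 1,3-bis(silyl enol ethers) with 1,3-dielectrophiles, the Mukaiyama addition of silyl enol ethers to acetals, and the SN1 alkylation of silyl ketene acetals by tertiary and allylic cations, which is known to join two quaternary carbons. Ring A closes 6-endo at the allyl cation (cation–enol ether mode); the only alternative would be a four-membered ring. The new quaternary stereocentre C1 is formed racemic and needs no control, because step 6 erases and resets it. The step needs orientation control (CMe2 next to C1, not next to C5), secured by the order of events: the unhindered terminal carbon of 10 meets the acetal carbon first and the gem-dimethyl terminus is left for the ring closure. It also needs C- rather than O-alkylation, secured because the second nucleophile is an O-silylated ketene acetal.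

Step 5
Reactants: 13 2-(trimethylsilyl)ethyl 1-(2-chloroprop-2-en-1-yl)-2,2-dimethyl-6-oxocyclohex-3-ene-1-carboxylate
Product: 14 2-(trimethylsilyl)ethyl 1-(2-chloroprop-2-en-1-yl)-2,2-dimethyl-6-oxocyclohexane-1-carboxylate (racemic)
Conditions: H2 (1 atm), RhCl(PPh3)3 (5 mol%), benzene–EtOH, 25 °C
Reagents that add atoms: none
Why: Homogeneous hydrogenation should reduce the cis-disubstituted ring alkene and leave the 1,1-disubstituted vinyl chloride and the silyl ester untouched; the ring alkene must go before the cation chemistry of step 8.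

Step 6
Reactants: 14 2-(trimethylsilyl)ethyl 1-(2-chloroprop-2-en-1-yl)-2,2-dimethyl-6-oxocyclohexane-1-carboxylate; 15 methyl prop-2-en-1-yl carbonate
Product: 18 (2S)-2-(2-chloroprop-2-en-1-yl)-3,3-dimethyl-2-(prop-2-en-1-yl)cyclohexan-1-one, via ammonium carboxylate 16 (not isolated), via ammonium enolate 17 (not isolated)
Conditions: Pd2(dba)3 (5 mol%), (S)-t-Bu-PHOX (12.5 mol%), Bu4N[Ph3SiF2] (1.2 equiv), THF, 25 → 40 °C
Reagents that add atoms: none
Why: Fluoride cleaves the silylethyl ester, the carboxylate loses CO2 to a tetrasubstituted enolate in which the racemic C1 centre is erased, and the ligand-bound allylpalladium cation from 15 allylates one enolate face (enantioconvergent decarboxylative Tsuji–Trost allylation), so C1 is set under ligand control.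

Step 7
Reactants: 18 (2S)-2-(2-chloroprop-2-en-1-yl)-3,3-dimethyl-2-(prop-2-en-1-yl)cyclohexan-1-one
Product: 19 (2S)-2-(2-chloroprop-2-en-1-yl)-1,3,3-trimethyl-2-(prop-2-en-1-yl)cyclohexan-1-ol (both carbinol epimers)
Conditions: MeLi, Et2O, −78 → 0 °C
Reagents that add atoms: methyllithium [Li]C
Why: 1,2-Addition to the ketone brings in the C6 methyl group; the carbinol configuration is irrelevant because C6 is ionised in the next step.

Step 8
Reactants: 19 (2S)-2-(2-chloroprop-2-en-1-yl)-1,3,3-trimethyl-2-(prop-2-en-1-yl)cyclohexan-1-ol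
Product: 20 cis-fused 4,4,7a-trimethyl-3a-(prop-2-en-1-yl)octahydro-2H-inden-2-one (3a-allyl and 7a-methyl syn; enantiomer as in the SMILES)
Conditions: HCO2H (90% aq.), 25 → 50 °C
Reagents that add atoms: water O
Why: Cationic chloro-olefin annulation: the tertiary cation at C6 is attacked by the terminal carbon of the 2-chloroallyl group on the neighbouring C1 (5-endo) and the α-chloro cation is hydrolysed to the C11 ketone; a three-atom tether between adjacent ring carbons should close cis, which places the C6 methyl syn to the C1 allyl group.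

Step 9
Reactants: 20 cis-fused 4,4,7a-trimethyl-3a-(prop-2-en-1-yl)octahydro-2H-inden-2-one
Product: 22 2-(cis-4,4,7a-trimethyl-2-oxooctahydro-3aH-inden-3a-yl)acetaldehyde, via ozonide 21 (not isolated)
Conditions: O3, CH2Cl2, −78 °C; then PPh3, −78 → 25 °C
Reagents that add atoms: ozone [O-][O+]=O
Why: Ozonolysis with reductive work-up shortens the allyl group to the C9–C8 aldehyde arm; no other alkene is present.

Step 10
Reactants: 22 2-(cis-4,4,7a-trimethyl-2-oxooctahydro-3aH-inden-3a-yl)acetaldehyde
Product: 24 8-[(tert-butyldimethylsilyl)oxy]-2,2,6-trimethyltricyclo[5.2.2.0(1,6)]undecan-11-one (target numbering; C8 epimers), via enol silane 23 (not isolated)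
Conditions: TBSOTf (1.3 equiv), Et3N (1.6 equiv), CH2Cl2, −78 → 0 °C
Reagents that add atoms: tert-butyldimethylsilyl trifluoromethanesulfonate CC(C)(C)[Si](C)(C)OS(=O)(=O)C(F)(F)F
Why: Enol silane formation in the flask followed by intramolecular Mukaiyama aldol addition closes bond C7–C8; only the enol silane toward C7 can reach the aldehyde through a five-membered ring, O-silylation should make formation of the strained ketol irreversible, and C7 is fixed by the ring while the C8 configuration is not relied on.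

Step 11
Reactants: 24 8-[(tert-butyldimethylsilyl)oxy]-2,2,6-trimethyltricyclo[5.2.2.0(1,6)]undecan-11-one
Product: 25 tert-butyldimethyl[(2,2,6-trimethyl-11-methylidenetricyclo[5.2.2.0(1,6)]undecan-8-yl)oxy]silane (C8 epimers)
Conditions: Ph3PCH3Br, KOtBu, toluene, 80 °C
Reagents that add atoms: methyltriphenylphosphonium bromide C[P+](c1ccccc1)(c1ccccc1)c1ccccc1.[Br-]
Why: Wittig methylenation of the C11 ketone; the silylated β-oxygen blocks retro-aldol cleavage, and β-elimination would need a bridgehead alkene.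

Step 12
Reactants: 25 tert-butyldimethyl[(2,2,6-trimethyl-11-methylidenetricyclo[5.2.2.0(1,6)]undecan-8-yl)oxy]silane
Product: 26 2,2,6-trimethyl-11-methylidenetricyclo[5.2.2.0(1,6)]undecan-8-ol (C8 epimers)
Conditions: Bu4NF, THF, 25 °C
Reagents that add atoms: none
Why: Fluoride cleavage of the silyl ether.

Step 13
Reactants: 26 2,2,6-trimethyl-11-methylidenetricyclo[5.2.2.0(1,6)]undecan-8-ol
Product: 27 2,2,6-trimethyl-11-methylidenetricyclo[5.2.2.0(1,6)]undecan-8-one
Conditions: DMP, NaHCO3, CH2Cl2, 25 °C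
Reagents that add atoms: none
Why: Dess–Martin oxidation converges both C8 epimers on one ketone; the β,γ-alkene cannot move into conjugation because that would need a bridgehead double bond.

Step 14
Reactants: 27 2,2,6-trimethyl-11-methylidenetricyclo[5.2.2.0(1,6)]undecan-8-one
Product: 28 2,2,6-trimethyl-11-methylidenetricyclo[5.2.2.0(1,6)]undecan-8-ol, 8-exo epimer (OH syn to the C6 bridge)
Conditions: LiAlH4, Et2O, −78 → 0 °C
Reagents that add atoms: none
Why: Hydride reduction of a norbornan-2-one with a syn methyl group on the one-carbon bridge: the exo face of C8 is shielded by the C6 methyl, so hydride should arrive from the endo face and give the exo alcohol (camphor-to-isoborneol type selectivity).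

Step 15
Reactants: 28 8-exo alcohol; 29 2,2-dimethyl-1,3-dioxane-4,6-dione
Product: 30 3-oxo-3-[(2,2,6-trimethyl-11-methylidenetricyclo[5.2.2.0(1,6)]undecan-8-yl)oxy]propanoic acid (8-exo)
Conditions: toluene, 110 °C
Reagents that add atoms: none
Why: Thermal acylation of the hindered alcohol by the cyclic malonate (ring opening with loss of acetone) gives the hydrogen malonate without a coupling reagent.

Step 16
Reactants: 30 hydrogen malonate ester; 31 3,4-dihydroxybenzaldehyde
Product: 33 2,2,6-trimethyl-11-methylidenetricyclo[5.2.2.0(1,6)]undecan-8-yl (2E)-3-(3,4-dihydroxyphenyl)prop-2-enoate (CNP0308742.2), via arylidene malonate 32 (not isolated)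
Conditions: pyridine, piperidine (cat.), 70 °C, argon
Reagents that add atoms: none
Why: Knoevenagel–Doebner condensation: condensation at the malonate CH2 and decarboxylation should give the (E)-cinnamate, and the free catechol needs no protection.

## Compound list

1 | 2,2,6-trimethyl-4H-1,3-dioxin-4-one | CC1=CC(=O)OC(C)(C)O1 | starting material
2 | 2-(trimethylsilyl)ethanol | C[Si](C)(C)CCO | starting material
3 | acetylketene | CC(=O)C=C=O | intermediate (not isolated)
4 | 2-(trimethylsilyl)ethyl 3-oxobutanoate | CC(=O)CC(=O)OCC[Si](C)(C)C | intermediate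
5 | 2,3-dichloroprop-1-ene | C=C(Cl)CCl | starting material
6 | sodium enolate of 4 | CC([O-])=CC(=O)OCC[Si](C)(C)C.[Na+] | intermediate (not isolated)
7 | 2-(trimethylsilyl)ethyl 2-acetyl-4-chloropent-4-enoate (racemic) | CC(=O)C(CC(Cl)=C)C(=O)OCC[Si](C)(C)C | intermediate
8 | 2-(trimethylsilyl)ethyl 2-(2-chloroprop-2-en-1-yl)-3-(trimethylsilyloxy)but-2-enoate (E/Z) | CC(O[Si](C)(C)C)=C(CC(Cl)=C)C(=O)OCC[Si](C)(C)C | intermediate (not isolated)
9 | lithium dienolate of 8 | [Li+].C=C(O[Si](C)(C)C)C(CC(Cl)=C)=C([O-])OCC[Si](C)(C)C | intermediate (not isolated)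
10 | 2-(2-chloroprop-2-en-1-yl)-1-[2-(trimethylsilyl)ethoxy]-1,3-bis(trimethylsilyloxy)buta-1,3-diene (E/Z) | C=C(O[Si](C)(C)C)C(CC(Cl)=C)=C(O[Si](C)(C)C)OCC[Si](C)(C)C | intermediate
11 | 1,1-dimethoxy-3-methylbut-2-ene | COC(OC)C=C(C)C | starting material
12 | open-chain 5-methoxy-7-methyl-3-oxooct-6-enoate silyl ketene acetal | COC(C=C(C)C)CC(=O)C(CC(Cl)=C)=C(O[Si](C)(C)C)OCC[Si](C)(C)C | intermediate (not isolated)
13 | 2-(trimethylsilyl)ethyl 1-(2-chloroprop-2-en-1-yl)-2,2-dimethyl-6-oxocyclohex-3-ene-1-carboxylate (racemic) | O=C1CC=CC(C)(C)C1(CC(Cl)=C)C(=O)OCC[Si](C)(C)C | intermediate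
14 | 2-(trimethylsilyl)ethyl 1-(2-chloroprop-2-en-1-yl)-2,2-dimethyl-6-oxocyclohexane-1-carboxylate (racemic) | O=C1CCCC(C)(C)C1(CC(Cl)=C)C(=O)OCC[Si](C)(C)C | intermediate
15 | methyl prop-2-en-1-yl carbonate | C=CCOC(=O)OC | starting material
16 | tetrabutylammonium 1-(2-chloroprop-2-en-1-yl)-2,2-dimethyl-6-oxocyclohexane-1-carboxylate | CCCC[N+](CCCC)(CCCC)CCCC.[O-]C(=O)C1(CC(Cl)=C)C(=O)CCCC1(C)C | intermediate (not isolated)
17 | tetrabutylammonium 2-(2-chloroprop-2-en-1-yl)-3,3-dimethylcyclohex-1-en-1-olate | CCCC[N+](CCCC)(CCCC)CCCC.[O-]C1=C(CC(Cl)=C)C(C)(C)CCC1 | intermediate (not isolated)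
18 | (2S)-2-(2-chloroprop-2-en-1-yl)-3,3-dimethyl-2-(prop-2-en-1-yl)cyclohexan-1-one | O=C1CCCC(C)(C)[C@]1(CC=C)CC(Cl)=C | intermediate
19 | (2S)-2-(2-chloroprop-2-en-1-yl)-1,3,3-trimethyl-2-(prop-2-en-1-yl)cyclohexan-1-ol (carbinol epimers) | CC1(O)CCCC(C)(C)[C@]1(CC=C)CC(Cl)=C | intermediate
20 | cis-fused 4,4,7a-trimethyl-3a-(prop-2-en-1-yl)octahydro-2H-inden-2-one (allyl and 7a-methyl syn) | O=C1C[C@@]2(CC=C)C(C)(C)CCC[C@@]2(C)C1 | intermediate
21 | ozonide (1,2,4-trioxolane) of 20 | O=C1C[C@@]2(CC3OCOO3)C(C)(C)CCC[C@@]2(C)C1 | intermediate (not isolated)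
22 | 2-(cis-4,4,7a-trimethyl-2-oxooctahydro-3aH-inden-3a-yl)acetaldehyde | O=C1C[C@@]2(CC=O)C(C)(C)CCC[C@@]2(C)C1 | intermediate
23 | tert-butyldimethylsilyl enol ether of 22 (enol toward C7) | CC(C)(C)[Si](C)(C)OC=1C[C@@]2(CC=O)C(C)(C)CCC[C@@]2(C)C=1 | intermediate (not isolated)
24 | 8-[(tert-butyldimethylsilyl)oxy]-2,2,6-trimethyltricyclo[5.2.2.0(1,6)]undecan-11-one (target numbering; C8 epimers) | O=C1C[C@]23CC(O[Si](C)(C)C(C)(C)C)[C@H]1[C@]2(C)CCCC3(C)C | intermediate
25 | tert-butyldimethyl[(2,2,6-trimethyl-11-methylidenetricyclo[5.2.2.0(1,6)]undecan-8-yl)oxy]silane (C8 epimers) | C=C1C[C@]23CC(O[Si](C)(C)C(C)(C)C)[C@H]1[C@]2(C)CCCC3(C)C | intermediate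
26 | 2,2,6-trimethyl-11-methylidenetricyclo[5.2.2.0(1,6)]undecan-8-ol (C8 epimers) | C=C1C[C@]23CC(O)[C@H]1[C@]2(C)CCCC3(C)C | intermediate
27 | 2,2,6-trimethyl-11-methylidenetricyclo[5.2.2.0(1,6)]undecan-8-one | C=C1C[C@]23CC(=O)[C@H]1[C@]2(C)CCCC3(C)C | intermediate
28 | 2,2,6-trimethyl-11-methylidenetricyclo[5.2.2.0(1,6)]undecan-8-ol, 8-exo (OH syn to the C6 bridge) | C=C1C[C@]23C[C@@H](O)[C@H]1[C@]2(C)CCCC3(C)C | intermediate
29 | 2,2-dimethyl-1,3-dioxane-4,6-dione | CC1(C)OC(=O)CC(=O)O1 | starting material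
30 | 3-oxo-3-[(2,2,6-trimethyl-11-methylidenetricyclo[5.2.2.0(1,6)]undecan-8-yl)oxy]propanoic acid (8-exo) | C=C1C[C@]23C[C@@H](OC(=O)CC(=O)O)[C@H]1[C@]2(C)CCCC3(C)C | intermediate
31 | 3,4-dihydroxybenzaldehyde | O=Cc1ccc(O)c(O)c1 | starting material
32 | 2-(3,4-dihydroxybenzylidene)malonic acid mono ester of 28 | C=C1C[C@]23C[C@@H](OC(=O)C(=Cc4ccc(O)c(O)c4)C(O)=O)[C@H]1[C@]2(C)CCCC3(C)C | intermediate (not isolated)
33 | 2,2,6-trimethyl-11-methylidenetricyclo[5.2.2.0(1,6)]undecan-8-yl (2E)-3-(3,4-dihydroxyphenyl)prop-2-enoate (CNP0308742.2) | C=C1C[C@]23C[C@@H](OC(=O)/C=C/c4ccc(O)c(O)c4)[C@H]1[C@]2(C)CCCC3(C)C | target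

## Step count and risks

Total steps: 16. Longest linear sequence: 16 steps (1 and 2 to 33).

Steps most likely to fail:

1. Step 4 (proposed new method). The first addition may occur at the gem-dimethyl terminus instead of the acetal carbon. The allyl cation may lose a proton to a diene faster than the hindered ketene acetal captures it. The ketene acetal may be protodesilylated before ring closure. Fallback with known chemistry, setting out from 7: double deprotonation (LDA, 2.2 equiv, THF, −78 → 0 °C) gives the β-keto ester dianion, which is alkylated at its γ-carbon by 1-bromo-3-methylbut-2-ene to give 2-(trimethylsilyl)ethyl 2-(2-chloroprop-2-en-1-yl)-7-methyl-3-oxooct-6-enoate F1. SnCl4 in CH2Cl2 at 0 °C then closes ring A by attack of the β-keto ester enol on the tertiary cation from the trisubstituted alkene. This comes back to the route at 14 and makes step 5 unnecessary.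

2. Step 6. Bimolecular allylation of the tetrasubstituted enolate next to the CMe2 group may be slow, so that protonation of the enolate competes and facial discrimination erodes. Fallback, setting out from 1 and using the intramolecular form of the same decarboxylative allylation: thermolysis of 1 with prop-2-en-1-ol gives prop-2-en-1-yl 3-oxobutanoate F2. Alkylation with 5 (NaH, THF) gives prop-2-en-1-yl 2-acetyl-4-chloropent-4-enoate F3. Dianion γ-alkylation with 1-bromo-3-methylbut-2-ene gives prop-2-en-1-yl 2-(2-chloroprop-2-en-1-yl)-7-methyl-3-oxooct-6-enoate F4. SnCl4 cyclisation gives prop-2-en-1-yl 1-(2-chloroprop-2-en-1-yl)-2,2-dimethyl-6-oxocyclohexane-1-carboxylate F5. Pd2(dba)3 with (S)-t-Bu-PHOX in THF at 25 °C then delivers the allyl group within the palladium–enolate ion pair with loss of CO2, and comes back to the route at 18.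

3. Step 8. The tertiary cation beside the quaternary C1 may undergo a 1,2-shift or elimination before ring closure, or the plain allyl group may compete as the nucleophile. Fallback, setting out from 18: dehydrochlorination (NaNH2, liquid NH3–THF) gives (2S)-3,3-dimethyl-2-(prop-2-en-1-yl)-2-(prop-2-yn-1-yl)cyclohexan-1-one F6. Alkyne hydration catalysed by Ph3PAuCl/AgOTf (MeOH–H2O) gives (2S)-3,3-dimethyl-2-(2-oxopropyl)-2-(prop-2-en-1-yl)cyclohexan-1-one F7. Aldol condensation (KOtBu, t-BuOH, 60 °C) gives 7,7-dimethyl-7a-(prop-2-en-1-yl)-1,4,5,6,7,7a-hexahydro-2H-inden-2-one F8. Conjugate addition of Me2CuLi with BF3·OEt2 (Et2O, −78 °C) should give the cis-fused ketone, and comes back to the route at 20.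

## Further compounds

F1 | step 4 | 2-(trimethylsilyl)ethyl 2-(2-chloroprop-2-en-1-yl)-7-methyl-3-oxooct-6-enoate | CC(C)=CCCC(=O)C(CC(Cl)=C)C(=O)OCC[Si](C)(C)C
F2 | step 6 | prop-2-en-1-yl 3-oxobutanoate | CC(=O)CC(=O)OCC=C
F3 | step 6 | prop-2-en-1-yl 2-acetyl-4-chloropent-4-enoate | CC(=O)C(CC(Cl)=C)C(=O)OCC=C
F4 | step 6 | prop-2-en-1-yl 2-(2-chloroprop-2-en-1-yl)-7-methyl-3-oxooct-6-enoate | CC(C)=CCCC(=O)C(CC(Cl)=C)C(=O)OCC=C
F5 | step 6 | prop-2-en-1-yl 1-(2-chloroprop-2-en-1-yl)-2,2-dimethyl-6-oxocyclohexane-1-carboxylate (racemic) | O=C1CCCC(C)(C)C1(CC(Cl)=C)C(=O)OCC=C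
F6 | step 8 | (2S)-3,3-dimethyl-2-(prop-2-en-1-yl)-2-(prop-2-yn-1-yl)cyclohexan-1-one | O=C1CCCC(C)(C)[C@]1(CC=C)CC#C
F7 | step 8 | (2S)-3,3-dimethyl-2-(2-oxopropyl)-2-(prop-2-en-1-yl)cyclohexan-1-one | O=C1CCCC(C)(C)[C@]1(CC=C)CC(C)=O
F8 | step 8 | 7,7-dimethyl-7a-(prop-2-en-1-yl)-1,4,5,6,7,7a-hexahydro-2H-inden-2-one (7a as in the SMILES) | O=C1C[C@@]2(CC=C)C(C)(C)CCCC2=C1
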